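**Retrosynthetic overview**

1. Last operations: the C8 ester (acid made from 4-methylfuran-2(5H)-one) and the C13 acetate are put on the tricyclic diol.
2. Key disconnection: C3–C4 and C1=C2 are cut together. The two-carbon unit C2–C3 leaves as (trimethylsilyl)ketene, and what remains is a nine-membered lactone (C1 acyl on the C4 oxygen) fused to the 5-ylidene butenolide. Forward, one carbanion-addition/Peterson annulation closes the 3(2H)-furanone and the ten-membered carbocycle together.
3. Enabling feature: C4–H is the ε-position of the dienyl butenolide C12(=O)–C11=C7–C6=C5 (lactone ring O, C6, C7, C11, C12), so its anion is an aromatic 2-oxidofuran with an exocyclic nucleophilic terminus at C4. The 1,4-oxygen bridge of the furanone is the ring oxygen of that nine-membered lactone, which holds the C1 carbonyl three atoms from C4.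
4. The bis-lactone comes from a 2,3,4-trisubstituted furan (masked butenolide) by Yamaguchi lactonisation, singlet-oxygen oxidation and dehydration. C8 (CBS reduction) and C10 (chiral bromo ester, Fukuyama coupling) are set on an open chain grown from furan-3,4-diyldimethanol by directed lithiation.
5. Ring order: furan (bought), nine-membered lactone, butenolide (by oxidation of the furan), then furanone and ten-membered carbocycle in the key step.

Key step: step 12

Locants: germacrane-type numbering of the target is used throughout: C1 (O–C=), C2 (=CH), C3 (C=O), C4 (quaternary, bears CH3), C5 (=CH), C6 (lactone O–C=), C7, C8 (CH–O), C9 (CH2), C10 (CH–CH3), C11, C12 (lactone C=O), C13 (CH2O). The target is (4S,8S,10S). TIPS = tri(propan-2-yl)silyl, TBS = tert-butyldimethylsilyl, TES = triethylsilyl.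

Remark on the chemistry: the C4 carbinol centre of all intermediates before the key step is temporary, because C4 is planarised there. The (4S) series from (S)-2-methyloxirane is drawn; the (4R) series is equally available from the (R)-epoxide if the C4–H bond of the (4S) lactone proves poorly aligned with the dienyl π system.

**Route**

Step 1
Reactants: 1 furan-3,4-diyldimethanol
Product: 2 mono-TIPS ether of 1
Conditions: NaH (1.0 equiv), THF, 0 °C; TIPSCl (1.0 equiv), 0 °C to rt
Reagents that add atoms: chlorotri(propan-2-yl)silane (TIPSCl), CC(C)[Si](Cl)(C(C)C)C(C)C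
Why: Williamson-type O-silylation of the monosodium alkoxide, which forms selectively from the symmetric diol with one equivalent of NaH, should stop at the mono-TIPS ether and creates no stereocentre.

Step 2
Reactants: 2 mono-TIPS ether; 3 (2S)-2-methyloxirane
Product: 5 (2S)-1-[3-(hydroxymethyl)-4-(TIPS-oxymethyl)furan-2-yl]propan-2-ol, via dilithiated furan 4 (not isolated)
Conditions: n-BuLi (2.2 equiv), THF, −78 to 0 °C; then 3 (1.5 equiv), CuI (10 mol %), −30 °C to rt; aq NH4Cl
Reagents that add atoms: none
Why: Alkoxide-directed ortho-lithiation metalates the ring carbon between the furan oxygen and the CH2OLi-bearing carbon (the bulky silyl ether does not direct), and copper-assisted SN2 opening of the epoxide at its CH2 carbon leaves the (S) carbinol centre of 3 untouched.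

Step 3
Reactants: 5 furan diol
Product: 7 (6S)-6-methyl-3-(TIPS-oxymethyl)-6,7-dihydro-4H-furo[3,2-c]pyran-4-one, via lactol 6 (not isolated)
Conditions: TEMPO (20 mol %), PhI(OAc)2 (2.5 equiv), CH2Cl2, rt
Reagents that add atoms: none
Why: Oxoammonium (TEMPO/PhI(OAc)2) oxidation converts the primary furylmethanol into the aldehyde, which closes onto the secondary hydroxyl to lactol 6 and is oxidised further to the six-membered lactone, so both oxygen functions are differentiated in one operation without touching the stereocentre.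

Step 4
Reactants: 7 furo-pyranone
Product: 9 S-ethyl 2-[(2S)-2-(TES-oxy)propyl]-4-(TIPS-oxymethyl)furan-3-carbothioate, via hydroxy thioester 8 (not isolated)
Conditions: Me3Al (3 equiv), EtSH (3 equiv), CH2Cl2, 0 °C to rt; aq potassium sodium tartrate; crude 8: TESOTf, 2,6-lutidine, CH2Cl2, −78 °C
Reagents that add atoms: ethanethiol, CCS; triethylsilyl trifluoromethanesulfonate (TESOTf), CC[Si](CC)(CC)OS(=O)(=O)C(F)(F)F
Why: Acyl substitution by dimethylaluminium ethanethiolate opens the lactone to the hydroxy thioester, and fast silylation with the silyl triflate at low temperature blocks relactonisation.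

Step 5
Reactants: 9 TES thioester; 10 methyl (2R)-3-bromo-2-methylpropanoate
Product: 12 methyl (2S)-2-methyl-4-oxo-4-{2-[(2S)-2-(TES-oxy)propyl]-4-(TIPS-oxymethyl)furan-3-yl}butanoate, via organozinc bromide 11 (not isolated)
Conditions: 10, Zn dust, I2 (5 mol %), DMA, 70 °C; then 9, PdCl2(PPh3)2 (5 mol %), toluene/DMA, rt
Reagents that add atoms: none
Why: Fukuyama coupling, in which zerovalent palladium inserts into the C–S bond and the β-zincated ester 11 transmetalates, should give the ketone chemoselectively under neutral conditions that cannot enolise the ester α-stereocentre taken over from 10.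

Step 6
Reactants: 12 γ-keto ester
Product: 14 methyl (2S,4S)-4-(TBS-oxy)-2-methyl-4-{2-[(2S)-2-(TES-oxy)propyl]-4-(TIPS-oxymethyl)furan-3-yl}butanoate, via hydroxy ester 13 (not isolated)
Conditions: (R)-2-methyl-CBS-oxazaborolidine (0.3 equiv), BH3·SMe2 (1.0 equiv), toluene, −30 °C; MeOH; then TBSOTf, 2,6-lutidine, CH2Cl2, −78 °C
Reagents that add atoms: tert-butyldimethylsilyl trifluoromethanesulfonate (TBSOTf), CC(C)(C)[Si](C)(C)OS(=O)(=O)C(F)(F)F
Why: Corey–Bakshi–Shibata reduction with the (R)-oxazaborolidine delivers hydride to the ketone face that gives the (8S)-carbinol when the di-ortho-substituted furyl group is the large substituent, and silylation of 13 before isolation prevents γ-lactonisation.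

Step 7
Reactants: 14 fully silylated ester
Product: 15 methyl (2S,4S)-4-(TBS-oxy)-4-{2-[(2S)-2-hydroxypropyl]-4-(TIPS-oxymethyl)furan-3-yl}-2-methylbutanoate
Conditions: PPTS (0.2 equiv), MeOH/CH2Cl2, 0 °C
Reagents that add atoms: none
Why: Acid-catalysed methanolysis cleaves the secondary triethylsilyl ether far faster than the secondary TBS and primary TIPS ethers (graded silyl ether lability).

Step 8
Reactants: 15 hydroxy ester
Product: 16 (2S,4S)-4-(TBS-oxy)-4-{2-[(2S)-2-hydroxypropyl]-4-(TIPS-oxymethyl)furan-3-yl}-2-methylbutanoic acid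
Conditions: LiOH·H2O (3 equiv), THF/MeOH/H2O, 0 °C to rt; then 1 M HCl to pH 4
Reagents that add atoms: lithium hydroxide, [Li+].[OH-]
Why: Saponification of the methyl ester at low temperature is faster than enolisation of the α-methyl centre, so C10 should keep its configuration.

Step 9
Reactants: 16 seco acid
Product: 18 furan-fused nine-membered lactone (4S,8S,10S), via mixed anhydride 17 (not isolated)
Conditions: 2,4,6-trichlorobenzoyl chloride (1.5 equiv), Et3N, THF, rt; then syringe-pump addition to DMAP (6 equiv), toluene, 80 °C, 1 mM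
Reagents that add atoms: none
Why: Yamaguchi macrolactonisation under high dilution, helped by the two adjacent substituents on the planar furan that hold acid and alcohol on the same side, should close the nine-membered lactone with retention at C4.

Step 10
Reactants: 18 furan lactone
Product: 20 hydroxybutenolide lactone (hemiketal at C6), via endoperoxide 19 (not isolated)
Conditions: O2, tetraphenylporphyrin (1 mol %), iPr2NEt (3 equiv), CH2Cl2, visible light, −78 °C; then rt
Reagents that add atoms: dioxygen, O=O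
Why: [4+2] cycloaddition of singlet oxygen across C6 and C12 followed by base-induced Kornblum–DeLaMare fragmentation of endoperoxide 19, which can only remove the single ring hydrogen at C12, makes C12 the lactone carbonyl and C6 the hemiketal carbon (epimers at C6 are inconsequential).

Step 11
Reactants: 20 hydroxybutenolide lactone
Product: 21 (4S,5E,8S,10S)-ylidene bis-lactone
Conditions: (CF3CO)2O (1.5 equiv), 2,6-lutidine (4 equiv), CH2Cl2, −40 to 0 °C
Reagents that add atoms: none
Why: Trifluoroacetylation of the tertiary hemiketal hydroxyl and E1 loss through the acyl-oxocarbenium ion removes a C5 proton to give the enol lactone, and the nine-membered ring permits only the (5E) geometry with C4 cis to C7.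

Step 12
Reactants: 21 ylidene bis-lactone; 22 (trimethylsilyl)ketene
Product: 26 (4S,8S,10S)-8-(TBS-oxy)-13-(TIPS-oxy)-1,4-epoxy-3-oxogermacra-1,5E,7(11)-trien-12,6-olide, via potassium 2-oxidofuran 23 (not isolated), via α-silyl enolate 24 (not isolated), via β-silyl alkoxide 25 (not isolated)
Conditions: KN(SiMe3)2 (1.05 equiv), 18-crown-6 (1.1 equiv), THF, −78 °C, 10 min; then 22 (1.5 equiv), −78 to −20 °C; AcOH (2 equiv)
Reagents that add atoms: none
Why: Proposed new method: KN(SiMe3)2 removes the C4 hydrogen, the ε-position of the C5=C6/C7=C11 dienyl butenolide, to give the aromatic 2-oxidofuran 23, whose exocyclic terminus C4 adds to the central carbon of the silylketene (C3–C4 bond) to give α-silyl enolate 24; its carbon C2 then adds to the lactone carbonyl C1 (25) and Peterson elimination of Me3SiOK leaves the C1=C2 enol ether. The closest known reaction types are the use of silylketenes as C(=O)–CH linchpins (carbanion addition to the ketene, then Peterson olefination of a carbonyl group by the α-silyl enolate) and the base-mediated Claisen-type cyclisation of α-acyloxy ketones to 3(2H)-furanones; new are the vinylogous (ε) carbon nucleophile and the lactone carbonyl as olefination partner. The furanone closes by 5-exo-trig attack of C2 on C1, which the ring oxygen holds three atoms from C4, and the same bridge makes the ten-membered carbocycle (C1 to C10) transannularly out of the nine-membered lactone, whose ring oxygen becomes the 1,4-oxygen bridge. C4, the only new stereocentre, is set by substrate control: in the ring-locked (4Z)-enol lactone 23 the C9–C10 bridge and the C8 silyloxy group cover the inner face, so the ketene is expected on the outer (Re) face, which gives (4S), while C8 and C10 are untouched and C5=C6 re-forms in the only geometry the ring allows. The step needs C-acylation at C4 instead of O12, C11 or C6: O-acylation gives an aryl-type ester enolate that can revert to ketene and 23, C11 and C6 are fully substituted ring carbons, and only the C4 adduct is drained irreversibly by the intramolecular Peterson step. The amide base is consumed before 22 is added, and the poor leaving group on C13 and the low temperature guard against E1cB loss of the C13 oxygen.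

Step 13
Reactants: 26 bis-silylated tricycle
Product: 27 (4S,8S,10S)-8,13-dihydroxy-1,4-epoxy-3-oxogermacra-1,5E,7(11)-trien-12,6-olide
Conditions: HF·pyridine, pyridine, THF, 0 °C to rt
Reagents that add atoms: none
Why: Fluoride-mediated cleavage of both silyl ethers with buffered HF·pyridine is expected to spare the vinylogous ester of the furanone and the dienyl lactone.

Step 14
Reactants: 27 tricyclic diol
Product: 28 (4S,8S,10S)-13-acetoxy-8-hydroxy-1,4-epoxy-3-oxogermacra-1,5E,7(11)-trien-12,6-olide
Conditions: AcCl (1.05 equiv), 2,4,6-collidine, CH2Cl2, −78 °C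
Reagents that add atoms: acetyl chloride, CC(Cl)=O
Why: Kinetically controlled acylation with acetyl chloride and a hindered pyridine base at low temperature selects the unhindered primary allylic hydroxyl over the hindered secondary C8 hydroxyl.

Step 15
Reactants: 29 4-methylfuran-2(5H)-one
Product: 32 (2Z)-4-(TBS-oxy)-3-methylbut-2-enoic acid, via sodium hydroxy enoate 30 (not isolated), via bis-silyl derivative 31 (not isolated)
Conditions: NaOH (1.0 equiv), H2O/MeOH, 0 °C to rt, evaporation; TBSCl (2.5 equiv), imidazole, DMF, rt; K2CO3 (1.1 equiv), MeOH/H2O, 0 °C; aq citric acid to pH 5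
Reagents that add atoms: sodium hydroxide, [Na+].[OH-]; tert-butylchlorodimethylsilane (TBSCl), CC(C)(C)[Si](C)(C)Cl
Why: Saponification of the butenolide keeps the (Z) geometry imposed by the ring, exhaustive silylation then selective solvolysis of the labile silyl ester leaves the silyl ether, and the protected (Z)-acid can no longer relactonise.

Step 16
Reactants: 28 13-acetate; 32 (Z)-silyloxy acid
Product: 33 (4S,8S,10S)-13-acetoxy-8-[(2Z)-4-(TBS-oxy)-3-methylbut-2-enoyloxy]-1,4-epoxy-3-oxogermacra-1,5E,7(11)-trien-12,6-olide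
Conditions: EDC·HCl (1.5 equiv), DMAP (0.3 equiv), CH2Cl2, 0 °C to rt
Reagents that add atoms: none
Why: Carbodiimide/DMAP (Steglich) esterification of the C8 hydroxyl at low temperature and low DMAP loading should avoid Z to E isomerisation of the enoate and base-induced loss of the C13 acetate.

Step 17
Reactants: 33 silyl-protected target
Product: 34 CNP0269057.1
Conditions: HF·pyridine, pyridine, THF, 0 °C
Reagents that add atoms: none
Why: Buffered HF·pyridine removes the primary TBS ether under weakly acidic conditions in which lactonisation of the (Z)-4-hydroxy enoate (with loss of the C8 alcohol) and acetate migration should be slow.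

**Compound list**

1 | furan-3,4-diyldimethanol | OCc1cocc1CO | starting material
2 | [4-(TIPS-oxymethyl)furan-3-yl]methanol | OCc1cocc1CO[Si](C(C)C)(C(C)C)C(C)C | intermediate
3 | (2S)-2-methyloxirane | C[C@H]1CO1 | starting material
4 | lithium [2-lithio-4-(TIPS-oxymethyl)furan-3-yl]methanolate | [Li]OCc1c([Li])occ1CO[Si](C(C)C)(C(C)C)C(C)C | intermediate
5 | (2S)-1-[3-(hydroxymethyl)-4-(TIPS-oxymethyl)furan-2-yl]propan-2-ol | C[C@H](O)Cc1occ(CO[Si](C(C)C)(C(C)C)C(C)C)c1CO | intermediate
6 | (6S)-6-methyl-3-(TIPS-oxymethyl)-6,7-dihydro-4H-furo[3,2-c]pyran-4-ol (lactol, both anomers) | C[C@H]1Cc2occ(CO[Si](C(C)C)(C(C)C)C(C)C)c2C(O)O1 | intermediate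
7 | (6S)-6-methyl-3-(TIPS-oxymethyl)-6,7-dihydro-4H-furo[3,2-c]pyran-4-one | C[C@H]1Cc2occ(CO[Si](C(C)C)(C(C)C)C(C)C)c2C(=O)O1 | intermediate
8 | S-ethyl 2-[(2S)-2-hydroxypropyl]-4-(TIPS-oxymethyl)furan-3-carbothioate | CCSC(=O)c1c(C[C@H](C)O)occ1CO[Si](C(C)C)(C(C)C)C(C)C | intermediate
9 | S-ethyl 2-[(2S)-2-(TES-oxy)propyl]-4-(TIPS-oxymethyl)furan-3-carbothioate | CCSC(=O)c1c(C[C@H](C)O[Si](CC)(CC)CC)occ1CO[Si](C(C)C)(C(C)C)C(C)C | intermediate
10 | methyl (2R)-3-bromo-2-methylpropanoate | COC(=O)[C@@H](C)CBr | starting material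
11 | bromo[(2R)-3-methoxy-2-methyl-3-oxopropyl]zinc | COC(=O)[C@@H](C)C[Zn]Br | intermediate
12 | methyl (2S)-2-methyl-4-oxo-4-{2-[(2S)-2-(TES-oxy)propyl]-4-(TIPS-oxymethyl)furan-3-yl}butanoate | COC(=O)[C@@H](C)CC(=O)c1c(C[C@H](C)O[Si](CC)(CC)CC)occ1CO[Si](C(C)C)(C(C)C)C(C)C | intermediate
13 | methyl (2S,4S)-4-hydroxy-2-methyl-4-{2-[(2S)-2-(TES-oxy)propyl]-4-(TIPS-oxymethyl)furan-3-yl}butanoate | COC(=O)[C@@H](C)C[C@H](O)c1c(C[C@H](C)O[Si](CC)(CC)CC)occ1CO[Si](C(C)C)(C(C)C)C(C)C | intermediate
14 | methyl (2S,4S)-4-(TBS-oxy)-2-methyl-4-{2-[(2S)-2-(TES-oxy)propyl]-4-(TIPS-oxymethyl)furan-3-yl}butanoate | COC(=O)[C@@H](C)C[C@H](O[Si](C)(C)C(C)(C)C)c1c(C[C@H](C)O[Si](CC)(CC)CC)occ1CO[Si](C(C)C)(C(C)C)C(C)C | intermediate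
15 | methyl (2S,4S)-4-(TBS-oxy)-4-{2-[(2S)-2-hydroxypropyl]-4-(TIPS-oxymethyl)furan-3-yl}-2-methylbutanoate | COC(=O)[C@@H](C)C[C@H](O[Si](C)(C)C(C)(C)C)c1c(C[C@H](C)O)occ1CO[Si](C(C)C)(C(C)C)C(C)C | intermediate
16 | (2S,4S)-4-(TBS-oxy)-4-{2-[(2S)-2-hydroxypropyl]-4-(TIPS-oxymethyl)furan-3-yl}-2-methylbutanoic acid | OC(=O)[C@@H](C)C[C@H](O[Si](C)(C)C(C)(C)C)c1c(C[C@H](C)O)occ1CO[Si](C(C)C)(C(C)C)C(C)C | intermediate
17 | mixed anhydride of acid 16 with 2,4,6-trichlorobenzoic acid | O=C(OC(=O)[C@@H](C)C[C@H](O[Si](C)(C)C(C)(C)C)c1c(C[C@H](C)O)occ1CO[Si](C(C)C)(C(C)C)C(C)C)c1c(Cl)cc(Cl)cc1Cl | intermediate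
18 | (4S,8S,10S) nine-membered lactone of 16 (C1 acyl on the C4 oxygen) fused to the furan at C6–C7; 8-OTBS, 13-OTIPS | O=C1O[C@@H](C)Cc2occ(CO[Si](C(C)C)(C(C)C)C(C)C)c2[C@@H](O[Si](C)(C)C(C)(C)C)C[C@@H]1C | intermediate
19 | 6,12-endoperoxide of furan lactone 18 (2,3,7-trioxabicyclo[2.2.1]heptene unit) | O=C1O[C@@H](C)CC23OOC(O2)C(CO[Si](C(C)C)(C(C)C)C(C)C)=C3[C@@H](O[Si](C)(C)C(C)(C)C)C[C@@H]1C | intermediate
20 | (4S,8S,10S) nine-membered 1,4-lactone fused to the 6-hydroxy-12,6-olide (C12 carbonyl, hemiketal at C6, both C6 epimers) | O=C1O[C@@H](C)CC2(O)OC(=O)C(CO[Si](C(C)C)(C(C)C)C(C)C)=C2[C@@H](O[Si](C)(C)C(C)(C)C)C[C@@H]1C | intermediate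
21 | (4S,5E,8S,10S) nine-membered 1,4-lactone fused to the 5-ylidene butenolide (12,6-olide, C5=C6, C7=C11); 8-OTBS, 13-OTIPS | O=C1O[C@@H](C)/C=C2/OC(=O)C(CO[Si](C(C)C)(C(C)C)C(C)C)=C2[C@@H](O[Si](C)(C)C(C)(C)C)C[C@@H]1C | intermediate
22 | (trimethylsilyl)ketene | C[Si](C)(C)C=C=O | starting material
23 | potassium 12-oxidofuran (2-oxidofuran) carrying the (4Z)-enol lactone C4=C5 | O=C1O/C(C)=C\c2oc([O-])c(CO[Si](C(C)C)(C(C)C)C(C)C)c2[C@@H](O[Si](C)(C)C(C)(C)C)C[C@@H]1C.[K+] | intermediate
24 | potassium enolate of the (4S)-4-[(trimethylsilyl)acetyl] derivative of 21 | O=C1O[C@](C)(C([O-])=C[Si](C)(C)C)/C=C2/OC(=O)C(CO[Si](C(C)C)(C(C)C)C(C)C)=C2[C@@H](O[Si](C)(C)C(C)(C)C)C[C@@H]1C.[K+] | intermediate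
25 | potassium 1-alkoxide of the bicyclic 2-(trimethylsilyl) hemiketal (C1–C2 bond formed, C3 ketone) | [O-]C12C([Si](C)(C)C)C(=O)[C@@](C)(O1)/C=C3/OC(=O)C(CO[Si](C(C)C)(C(C)C)C(C)C)=C3[C@@H](O[Si](C)(C)C(C)(C)C)C[C@@H]2C.[K+] | intermediate
26 | (4S,8S,10S)-8-(TBS-oxy)-13-(TIPS-oxy)-1,4-epoxy-3-oxogermacra-1,5E,7(11)-trien-12,6-olide | CC(C)[Si](OCC1=C2/C(=C\[C@]3(C)OC(=CC3=O)[C@@H](C)C[C@@H]2O[Si](C)(C)C(C)(C)C)OC1=O)(C(C)C)C(C)C | intermediate
27 | (4S,8S,10S)-8,13-dihydroxy-1,4-epoxy-3-oxogermacra-1,5E,7(11)-trien-12,6-olide | OCC1=C2/C(=C\[C@]3(C)OC(=CC3=O)[C@@H](C)C[C@@H]2O)OC1=O | intermediate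
28 | (4S,8S,10S)-13-acetoxy-8-hydroxy-1,4-epoxy-3-oxogermacra-1,5E,7(11)-trien-12,6-olide | CC(=O)OCC1=C2/C(=C\[C@]3(C)OC(=CC3=O)[C@@H](C)C[C@@H]2O)OC1=O | intermediate
29 | 4-methylfuran-2(5H)-one | CC1=CC(=O)OC1 | starting material
30 | sodium (2Z)-4-hydroxy-3-methylbut-2-enoate | [Na+].[O-]C(=O)/C=C(/C)CO | intermediate
31 | tert-butyldimethylsilyl (2Z)-4-(TBS-oxy)-3-methylbut-2-enoate | CC(C)(C)[Si](C)(C)OC(=O)/C=C(/C)CO[Si](C)(C)C(C)(C)C | intermediate
32 | (2Z)-4-(TBS-oxy)-3-methylbut-2-enoic acid | OC(=O)/C=C(/C)CO[Si](C)(C)C(C)(C)C | intermediate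
33 | (4S,8S,10S)-13-acetoxy-8-[(2Z)-4-(TBS-oxy)-3-methylbut-2-enoyloxy]-1,4-epoxy-3-oxogermacra-1,5E,7(11)-trien-12,6-olide | CC(=O)OCC1=C2/C(=C\[C@]3(C)OC(=CC3=O)[C@@H](C)C[C@@H]2OC(=O)/C=C(/C)CO[Si](C)(C)C(C)(C)C)OC1=O | intermediate
34 | CNP0269057.1, (4S,8S,10S)-13-acetoxy-8-[(2Z)-4-hydroxy-3-methylbut-2-enoyloxy]-1,4-epoxy-3-oxogermacra-1,5E,7(11)-trien-12,6-olide | CC(=O)OCC1=C2/C(=C\[C@]3(C)OC(=CC3=O)[C@@H](C)C[C@@H]2OC(=O)/C=C(/C)CO)OC1=O | target

**Step count**

Total steps: 17. Longest linear sequence: 16 (steps 1 to 14, then 16 and 17); step 15 makes the side-chain acid.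

**Steps most likely to fail**

1. Step 12 (Proposed new method). What may go wrong:
- acylation of the ambident 2-oxidofuran at oxygen or at the ring carbons C6 or C11 instead of at C4;
- slow deprotonation if the C4–H bond is poorly aligned with the dienyl π system inside the nine-membered ring;
- transannular acyl transfer from the ring oxygen to C6 (ring contraction) before the ketene is trapped;
- E1cB loss of the C13 silyloxy group;
- attack on the inner face of C4, which would give the (4R) epimer.

Fallback with known reaction types, from 21 back to 26, in which the two bonds are made one after the other and no free enolate is exposed to the lactone. Soft enolisation of 21 (TBSOTf, Et3N, CH2Cl2, −78 °C) should give the silyl trienol ether F1. A BF3·OEt2-promoted vinylogous Mukaiyama aldol addition to acetaldehyde at the remote terminus C4 should give the C4 hydroxyethyl lactone F2. Dess–Martin oxidation should give the C4 acetyl lactone F3, an α-acyloxy methyl ketone. Enolisation of its methyl group with LiN(SiMe3)2 (THF, −78 °C) should be followed by intramolecular Claisen-type addition to the lactone carbonyl, and dehydration on work-up with camphorsulfonic acid (the classical 3(2H)-furanone synthesis) then returns to 26.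

2. Step 9. What may go wrong: intermolecular acylation (diolide and oligomers) outruns closure of the strained nine-membered ring, and ketene formation from the activated acid erodes the configuration at C10.

Fallback, from 16 back to 26: close the ring by activating the alcohol instead of the acid. Mitsunobu lactonisation of 16 (PPh3, diisopropyl azodicarboxylate, toluene, high dilution) forms the C4–O bond by SN2 displacement with inversion and should give the (4R)-furan lactone F4. Steps 10 and 11 applied to F4 should give the (4R)-hydroxybutenolide lactone F5 and the (4R)-ylidene bis-lactone F6. Step 12 on F6 returns to 26, because C4 is planarised there.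

3. Step 11. What may go wrong: ionisation of the allylic C4–O bond or opening of the hemiketal to the keto acid competes with loss of the C5 proton, and the product, with its acidic C4–H and twisted diene, decomposes on isolation.

Fallback, from 20 back to 21: make the C5=C6 bond by dehydrogenation instead of dehydration. NaBH4 reduction of 20 (through its open keto-acid form, MeOH, 0 °C, then mild acid) should give the γ-unsubstituted butenolide F7. Silylation (TBSOTf, Et3N) should give the 2-silyloxyfuran F8. Saegusa–Ito oxidation with Pd(OAc)2 in MeCN removes a C5 hydrogen and should give 21 in the ring-enforced (5E) geometry.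

Further compounds
F1 | step 12 | silyl trienol ether: 12-(TBS-oxy)furan carrying the (4Z)-enol lactone, 8-OTBS, 13-OTIPS | O=C1O/C(C)=C\c2oc(O[Si](C)(C)C(C)(C)C)c(CO[Si](C(C)C)(C(C)C)C(C)C)c2[C@@H](O[Si](C)(C)C(C)(C)C)C[C@@H]1C
F2 | step 12 | (4S)-4-(1-hydroxyethyl) derivative of bis-lactone 21 (both carbinol epimers) | O=C1O[C@](C)(C(C)O)/C=C2/OC(=O)C(CO[Si](C(C)C)(C(C)C)C(C)C)=C2[C@@H](O[Si](C)(C)C(C)(C)C)C[C@@H]1C
F3 | step 12 | (4S)-4-acetyl derivative of bis-lactone 21 | O=C1O[C@](C)(C(C)=O)/C=C2/OC(=O)C(CO[Si](C(C)C)(C(C)C)C(C)C)=C2[C@@H](O[Si](C)(C)C(C)(C)C)C[C@@H]1C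
F4 | step 9 | (4R,8S,10S)-furan lactone, C4 epimer of 18 | O=C1O[C@H](C)Cc2occ(CO[Si](C(C)C)(C(C)C)C(C)C)c2[C@@H](O[Si](C)(C)C(C)(C)C)C[C@@H]1C
F5 | step 9 | (4R,8S,10S)-hydroxybutenolide lactone, C4 epimer of 20 | O=C1O[C@H](C)CC2(O)OC(=O)C(CO[Si](C(C)C)(C(C)C)C(C)C)=C2[C@@H](O[Si](C)(C)C(C)(C)C)C[C@@H]1C
F6 | step 9 | (4R,5E,8S,10S)-ylidene bis-lactone, C4 epimer of 21 | O=C1O[C@H](C)/C=C2/OC(=O)C(CO[Si](C(C)C)(C(C)C)C(C)C)=C2[C@@H](O[Si](C)(C)C(C)(C)C)C[C@@H]1C
F7 | step 11 | (4S,8S,10S) nine-membered lactone fused to the γ-unsubstituted butenolide (C6–H, both epimers) | O=C1O[C@@H](C)CC2OC(=O)C(CO[Si](C(C)C)(C(C)C)C(C)C)=C2[C@@H](O[Si](C)(C)C(C)(C)C)C[C@@H]1C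
F8 | step 11 | 12-(TBS-oxy)furan (2-silyloxyfuran) of F7 | O=C1O[C@@H](C)Cc2oc(O[Si](C)(C)C(C)(C)C)c(CO[Si](C(C)C)(C(C)C)C(C)C)c2[C@@H](O[Si](C)(C)C(C)(C)C)C[C@@H]1C
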